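**Retrosynthetic overview**
1. Target 13 comes from triol 10 by acylation of the secondary hydroxyl on the seven-membered ring with a protected 4-hydroxybenzoyl unit, then release of the phenol.
2. The five-membered ring is closed second. Reductive opening of epoxide 9 and closure onto the side-chain ketone forms the bond between the ring-fusion CH and the carbinol carbon (farnesane C6–C10), and gives both new hydroxyls and the trans fusion.
3. Epoxide 9 comes from aldol 8 by hydroxyl-directed epoxidation; 8 comes from aldehyde 5 and 3-methylbutan-2-one (farnesane C9–C13) by a proline aldol.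
4. The seven-membered ring is closed first. The linalyl-type tertiary acetate 3 is ionized and captured by C7 of the 6,7-olefin (as a dienamine), forming the farnesane C1–C7 bond and the quaternary centre. The order, 1,7-closure then 6,10-closure, is that of the proposed daucane biogenesis.
5. Enal 3 comes from linalyl acetate 1 by allylic oxidation.

Assumption: one enantiomer of the amine in step 2 is taken to give (R)-5 (a calibration run settles which); racemic linalyl acetate is used because its stereocentre is destroyed.

**Route**

Step 1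
Reactants: 1 linalyl acetate
Product: 3 (6E)-3,7-dimethyl-8-oxoocta-1,6-dien-3-yl acetate, via allylic alcohol 2 (not isolated)
Conditions: SeO2 (1.2 equiv), 1,4-dioxane, 80 °C
Reagents that add atoms: selenium dioxide, O=[Se]=O
Why: Riley oxidation (ene reaction of SeO2 followed by a 2,3-sigmatropic shift) attacks the (E)-methyl group of the trisubstituted olefin selectively and carries the primary allylic alcohol on to the (E)-enal, while the tertiary allylic acetate and the vinyl group are left alone.

Step 2
Reactants: 3 (6E)-3,7-dimethyl-8-oxoocta-1,6-dien-3-yl acetate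
Product: 5 (R)-1,5-dimethylcyclohepta-2,5-diene-1-carbaldehyde, via dienamine 4 (not isolated)
Conditions: Pd(PPh3)4 (5 mol %), N1,N1-diethyl-3,3-dimethylbutane-1,2-diamine (20 mol %) of the appropriate hand for (R)-5, CF3SO3H (20 mol %), MeCN (0.02 M), 40 °C
Reagents that add atoms: none
Why: Proposed new method: the primary amine condenses with the α-branched enal to a dienamine whose nucleophilic α-carbon (the γ-carbon cannot reach the allyl terminus without a five-membered endo closure) attacks, anti to the metal, the unsubstituted terminus of the π-allyl complex that zerovalent palladium forms from the tertiary allylic acetate, so that the cyclohepta-2,5-diene closes through a boat-like transition state (attack on the tertiary terminus would join two fully substituted carbons and is disfavoured) and the tert-butyl group of the amine shields one dienamine face to set the quaternary centre as (R); the closest known reaction types are the amine/palladium co-catalyzed intramolecular Tsuji–Trost α-allylation of aldehydes and the chiral primary amine/palladium α-allylation of α-branched aldehydes to quaternary centres.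

Step 3
Reactants: 5 (R)-1,5-dimethylcyclohepta-2,5-diene-1-carbaldehyde; 6 3-methylbutan-2-one
Product: 8 (1R)-1-[(1R)-1,5-dimethylcyclohepta-2,5-dien-1-yl]-1-hydroxy-4-methylpentan-3-one, via enamine 7 (not isolated)
Conditions: L-proline (30 mol %), 6 (20 equiv), DMSO, 25 °C
Reagents that add atoms: none
Why: Proline-catalyzed direct aldol reaction (enamine catalysis): the less substituted enamine of the methyl ketone adds to the non-enolizable α-quaternary aldehyde through the hydrogen-bonded chair transition state, so the new carbinol centre is set as (R) by the catalyst, as with other α-branched aldehydes.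

Step 4
Reactants: 8 (1R)-1-[(1R)-1,5-dimethylcyclohepta-2,5-dien-1-yl]-1-hydroxy-4-methylpentan-3-one
Product: 9 (1R)-1-[(1S,6S,7R)-3,6-dimethyl-8-oxabicyclo[5.1.0]oct-3-en-6-yl]-1-hydroxy-4-methylpentan-3-one
Conditions: VO(acac)2 (5 mol %), t-BuOOH (1.5 equiv), toluene, 0 to 25 °C
Reagents that add atoms: tert-butyl hydroperoxide, CC(C)(C)OO
Why: Hydroxyl-directed vanadium-catalyzed epoxidation (Sharpless–Michaelson type): the homoallylic hydroxyl binds the vanadium peroxide and delivers oxygen to the neighbouring cis-disubstituted ring olefin on the face that carries the side chain, which fixes both epoxide centres, while the trisubstituted olefin can only be reached through a larger and slower chelate.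

Step 5
Reactants: 9 (1R)-1-[(1S,6S,7R)-3,6-dimethyl-8-oxabicyclo[5.1.0]oct-3-en-6-yl]-1-hydroxy-4-methylpentan-3-one
Product: 10 (1R,3R,3aS,4S,8aR)-6,8a-dimethyl-3-(propan-2-yl)-1,2,3,3a,4,5,8,8a-octahydroazulene-1,3,4-triol
Conditions: (C5H5)2TiCl2 (2.5 equiv), Zn (5 equiv), THF, 25 °C; then 1 M HCl
Reagents that add atoms: none
Why: Nugent–RajanBabu reductive epoxide opening followed by a 5-exo radical addition to the ketone: (C5H5)2TiCl (trivalent titanium) cleaves the C–O bond at the epoxide carbon next to the quaternary centre, the radical adds to the carbonyl carbon anti to the bulky titanium alkoxide on the neighbouring carbon (hence the trans ring fusion, because the epoxide was syn to the side chain) with the isopropyl group turned away from that carbon (hence the configuration of the tertiary carbinol), and a second equivalent of the titanium reagent traps the alkoxyl radical so that the addition is not reversed.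

Step 6
Reactants: 10 (1R,3R,3aS,4S,8aR)-6,8a-dimethyl-3-(propan-2-yl)-1,2,3,3a,4,5,8,8a-octahydroazulene-1,3,4-triol; 11 4-acetoxybenzoyl chloride
Product: 12 (1R,3R,3aS,4S,8aR)-1,3-dihydroxy-6,8a-dimethyl-3-(propan-2-yl)-1,2,3,3a,4,5,8,8a-octahydroazulen-4-yl 4-(acetyloxy)benzoate
Conditions: 11 (1.1 equiv), pyridine, DMAP (10 mol %), CH2Cl2, −20 to 0 °C
Reagents that add atoms: none
Why: DMAP-catalyzed esterification (nucleophilic acyl substitution) selects the secondary hydroxyl on the seven-membered ring because the other secondary hydroxyl is neopentylic and cis to the angular methyl group and the third hydroxyl is tertiary; no stereocentre is touched.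

Step 7
Reactants: 12 (1R,3R,3aS,4S,8aR)-1,3-dihydroxy-6,8a-dimethyl-3-(propan-2-yl)-1,2,3,3a,4,5,8,8a-octahydroazulen-4-yl 4-(acetyloxy)benzoate
Product: 13 (1R,3R,3aS,4S,8aR)-1,3-dihydroxy-6,8a-dimethyl-3-(propan-2-yl)-1,2,3,3a,4,5,8,8a-octahydroazulen-4-yl 4-hydroxybenzoate
Conditions: NH3 (7 M in MeOH), 0 °C
Reagents that add atoms: none
Why: Aminolysis of the aryl acetate (nucleophilic acyl substitution) is much faster than attack on the secondary alkyl benzoate, and the phenol set free deactivates the remaining ester further, so the benzoate and all stereocentres survive.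

**Compound list**
1 | linalyl acetate (3,7-dimethylocta-1,6-dien-3-yl acetate, racemic) | CC(C)=CCCC(C)(OC(C)=O)C=C | starting material
2 | (6E)-8-hydroxy-3,7-dimethylocta-1,6-dien-3-yl acetate | OC/C(C)=C/CCC(C)(OC(C)=O)C=C | intermediate
3 | (6E)-3,7-dimethyl-8-oxoocta-1,6-dien-3-yl acetate | O=C/C(C)=C/CCC(C)(OC(C)=O)C=C | intermediate
4 | dienamine of 3: the aldehyde condensed as a 1-amino-1,3-diene (3Z) on the primary nitrogen of N1,N1-diethyl-3,3-dimethylbutane-1,2-diamine (hand of the diamine not drawn) | C=CC(C)(OC(C)=O)C/C=C\C(C)=CNC(CN(CC)CC)C(C)(C)C | intermediate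
5 | (R)-1,5-dimethylcyclohepta-2,5-diene-1-carbaldehyde | CC1=CC[C@@](C)(C=O)C=CC1 | intermediate
6 | 3-methylbutan-2-one | CC(=O)C(C)C | starting material
7 | enamine of 6 on L-proline: (S)-1-(3-methylbut-1-en-2-yl)pyrrolidine-2-carboxylic acid | C=C(C(C)C)N1CCC[C@H]1C(=O)O | intermediate
8 | (1R)-1-[(1R)-1,5-dimethylcyclohepta-2,5-dien-1-yl]-1-hydroxy-4-methylpentan-3-one | CC1=CC[C@@](C)([C@H](O)CC(=O)C(C)C)C=CC1 | intermediate
9 | (1R)-1-[(1S,6S,7R)-3,6-dimethyl-8-oxabicyclo[5.1.0]oct-3-en-6-yl]-1-hydroxy-4-methylpentan-3-one (epoxide syn to the side chain) | CC1=CC[C@@](C)([C@H](O)CC(=O)C(C)C)[C@H]2O[C@H]2C1 | intermediate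
10 | (1R,3R,3aS,4S,8aR)-6,8a-dimethyl-3-(propan-2-yl)-1,2,3,3a,4,5,8,8a-octahydroazulene-1,3,4-triol | CC1=CC[C@@]2(C)[C@H](O)C[C@@](O)(C(C)C)[C@@H]2[C@@H](O)C1 | intermediate
11 | 4-acetoxybenzoyl chloride | CC(=O)Oc1ccc(cc1)C(Cl)=O | starting material
12 | (1R,3R,3aS,4S,8aR)-1,3-dihydroxy-6,8a-dimethyl-3-(propan-2-yl)-1,2,3,3a,4,5,8,8a-octahydroazulen-4-yl 4-(acetyloxy)benzoate | CC1=CC[C@@]2(C)[C@H](O)C[C@@](O)(C(C)C)[C@@H]2[C@@H](OC(=O)c2ccc(OC(C)=O)cc2)C1 | intermediate
13 | (1R,3R,3aS,4S,8aR)-1,3-dihydroxy-6,8a-dimethyl-3-(propan-2-yl)-1,2,3,3a,4,5,8,8a-octahydroazulen-4-yl 4-hydroxybenzoate | CC1=CC[C@@]2(C)[C@H](O)C[C@@](O)(C(C)C)[C@@H]2[C@@H](OC(=O)c2ccc(O)cc2)C1 | target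

**Step count and risks**
Total steps: 7. Longest linear sequence: 7 (1 to 13).

Steps most likely to fail:

Step 2 (the seven-membered ring closure is untested; five-membered closure at the tertiary allyl terminus, diene formation by elimination, or low enantioselectivity are the likely failures).

Step 4 (the trisubstituted ring olefin is intrinsically more nucleophilic and is also within reach of the hydroxyl, so a mixture of epoxides is possible). The fallback sets out from 8 and comes back at 9. Compound 8 is acylated with Boc2O and DMAP to the tert-butyl carbonate F1. IBr in toluene at −85 °C cyclizes F1 to the six-membered cyclic iodocarbonate F2: only the olefin next to the quaternary carbon can close a six-membered ring, oxygen is delivered on the side-chain face and iodine goes trans onto the far carbon. K2CO3 in MeOH at 0 °C then cleaves the carbonate, and the alkoxide displaces the iodide to give epoxide 9.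

Step 5 (epoxide homolysis may occur at the wrong carbon, the radical may be reduced or deoxygenated before it adds to the ketone, or the fusion may come out cis). The fallback sets out from 5 and comes back at 10, closing the ring by a polar epoxide–olefin cyclization.
- Aldehyde 5 is allylated with B-allyldiisopinocampheylborane (the enantiomer that gives the (R)-carbinol) to the homoallylic alcohol F3.
- VO(acac)2 and t-BuOOH give the epoxide F4, syn to the side chain.
- Cross-metathesis with 2-methylbut-2-ene (second-generation Grubbs catalyst, RuCl2(=CHPh)(PCy3)(H2IMes)) gives the prenyl epoxide F5.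
- Et2AlCl in CH2Cl2 at −78 °C brings about backside attack of the trisubstituted olefin on the epoxide carbon next to the quaternary centre (trans fusion by inversion), and the tertiary cation loses a proton to give the isopropylidene diol F6.
- Ozonolysis with one equivalent of O3 at −78 °C (Me2S work-up) cleaves the tetrasubstituted olefin to the ketone F7.
- i-PrMgCl with CeCl3 in THF at −78 °C adds from the face opposite the angular methyl group to give 10.

Further compounds
F1 | step 4 | tert-butyl (1R)-1-[(1R)-1,5-dimethylcyclohepta-2,5-dien-1-yl]-4-methyl-3-oxopentyl carbonate | CC1=CC[C@@](C)([C@H](OC(=O)OC(C)(C)C)CC(=O)C(C)C)C=CC1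
F2 | step 4 | six-membered cyclic iodocarbonate of 8 (carbonate across the carbinol carbon and the near olefin carbon on the side-chain face, iodine trans on the far carbon) | CC1=CC[C@@]2(C)[C@@H](CC(=O)C(C)C)OC(=O)O[C@H]2[C@H](I)C1
F3 | step 5 | (1R)-1-[(1R)-1,5-dimethylcyclohepta-2,5-dien-1-yl]but-3-en-1-ol | CC1=CC[C@@](C)([C@H](O)CC=C)C=CC1
F4 | step 5 | (1R)-1-[(1S,6S,7R)-3,6-dimethyl-8-oxabicyclo[5.1.0]oct-3-en-6-yl]but-3-en-1-ol | CC1=CC[C@@](C)([C@H](O)CC=C)[C@H]2O[C@H]2C1
F5 | step 5 | (1R)-1-[(1S,6S,7R)-3,6-dimethyl-8-oxabicyclo[5.1.0]oct-3-en-6-yl]-4-methylpent-3-en-1-ol | CC1=CC[C@@](C)([C@H](O)CC=C(C)C)[C@H]2O[C@H]2C1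
F6 | step 5 | (1R,3aS,4S,8aR)-6,8a-dimethyl-3-(propan-2-ylidene)-1,2,3,3a,4,5,8,8a-octahydroazulene-1,4-diol | CC1=CC[C@@]2(C)[C@H](O)CC(=C(C)C)[C@@H]2[C@@H](O)C1
F7 | step 5 | (3R,3aR,8S,8aS)-3,8-dihydroxy-3a,6-dimethyl-3,3a,4,7,8,8a-hexahydroazulen-1(2H)-one | CC1=CC[C@@]2(C)[C@H](O)CC(=O)[C@@H]2[C@@H](O)C1
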